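If someone else was to take over this bench, I wanted them to find the flask explained, so I wrote down what I charged, how it reacts and what was asked.

electrophile 20 mM; protonated nucleophile 30.0 mM; time 4.0 d

    electrophile + nucleophile → acid set free + product (k1 = 3.4 /M/h)
    nucleophile + acid set free ⇌ protonated nucleophile, settled at all times (K2 = 1.7 × 10⁵ /M)
    free base + product ⇌ idle adduct, settled at all times (K3 = 44 /M)
    acid set free + free base ⇌ salt of the base, settled at all times (K4 = 5.6 × 10⁵ /M)
    crystals ⇌ product, rate k5*(cs5 - [product]) while solid is left; crystals form when [product] > cs5 (cs5 = 8.3 mM, k5 = 0.27 /h)

1. the concentration of free base at which the part of the electrophile that has reacted at 4.0 d is just 70 %, in mM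

I charged the nucleophile in its protonated form, so I counted protons first. Each electrophile that reacted used one free nucleophile and set one acid free, and because the free base holds a proton more tightly than the nucleophile does, I booked the free base to pay twice: once to strip a protonated nucleophile and once to catch the acid. I called this the proton bill, the stoichiometric demand of free base for the part wanted, and it came to 28.0 mM. Reaching that part in 4.0 d also asked for a time-mean [nucleophile] of 3.69 mM, so I took the bill as my lower end and the bill plus that mean, 31.7 mM, as my upper end.

At 4.0 d the flask should hold 6.00 mM of electrophile and 14.0 mM of product, idle adduct and crystals counted, which is more than the 8.3 mM that dissolves. I therefore expected crystals, and separately I noted that the free base was not to be trimmed towards the bill.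

The forecast put the free base at 29.2 mM, within 28.8 mM to 29.6 mM, on these grounds: “Free acid is negligible, so the base simply exchanges protons with the nucleophile”.

The flask needed 29.0 mM of free base, 1.00 mM above the bill and close to the forecast. A second flask, otherwise the same, held 23.2 mM of free base, and its electrophile had reacted to 58.0 % at 4.0 d. At the same bill per electrophile, that charge of free base pays for 58.1 % of the electrophile.

The numbers are assumed; the flask was simulated.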